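Its constants are invented; no experiment stands behind them.

I decide to count the life of this catalyst rather than the hours of the flask.

    reagent + free catalyst → spent catalyst (k1 = 0.116 L mol⁻¹ h⁻¹, Ea1 = 70.0 kJ mol⁻¹)
    reagent + free catalyst + left-handed substrate → free catalyst + left-handed product (k2 = 3320 L² mol⁻² h⁻¹, Ea2 = 52.0 kJ mol⁻¹)
    reagent + free catalyst + right-handed substrate → free catalyst + right-handed product (k3 = 37.3 L² mol⁻² h⁻¹, Ea3 = 60.0 kJ mol⁻¹)
    left-handed substrate ⇌ right-handed substrate (k4 = 0.00841 h⁻¹, Ea4 = 91.0 kJ mol⁻¹)
    (constants at 20 °C)

all flasks: left-handed substrate 0.046 M; reagent 0.138 M; free catalyst 92 µM; right-handed substrate 0.046 M; time 4.0 d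

| charge | remark | temperature |
|---|---|---|
| Friday's | at 20 °C until 3.0 d, from then on at 70 °C |  |
| Saturday's |  | 20 °C |
| Monday's |  | 45 °C |
| Wednesday's |  | 70 °C |

* the flask with the highest amount of left-handed product, in percent of the left-handed substrate and right-handed substrate together charged ("all alike" if they lie within 1.5 percentage points) (Friday's / Saturday's / Monday's / Wednesday's / all alike)
* final left-handed product, as a percentage of the left-handed substrate and right-handed substrate together charged, in Friday's
* final left-handed product, as a percentage of the left-handed substrate and right-handed substrate together charged, in Saturday's
* final left-handed product, as a percentage of the left-handed substrate and right-handed substrate together charged, in Monday's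
* final left-handed product, as a percentage of the left-handed substrate and right-handed substrate together charged, in Wednesday's

- free catalyst is single-handed; left-handed substrate and right-handed substrate are mirror images of each other, charged as a racemate, each of them at the stated concentration
- constants are those at 20 °C; use the activation energies for any other temperature

The bench rule says that a catalyst comes back from each turn, so a warmer flask gives more product sooner, and the left-handed turnover does speed up 22-fold from 20 °C to 70 °C. The rule holds while the free catalyst outlives the run. But the reagent destroys it: at the charged reagent and 20 °C its half-life is 1.80 d, shorter than the 4.0 d of the run. Over the same span its death speeds up 65.7-fold, more than the turnover, as the ratio of the two activation energies, 1.35, says.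

Both the death and the turnover per left-handed substrate go with reagent times free catalyst, so their quotient contains neither, and it integrates in closed form whatever the reagent does. With racemisation set aside, the natural logarithm of the factor by which left-handed substrate falls equals the turnover constant over the death constant, times the free catalyst spent. With the whole charge spent this is 2.63 at 20 °C, and I call it the catalyst budget. At 70 °C it is 0.898, smaller.

I set aside the right-handed turnover, since at the start of Friday's the left-handed path uses reagent 89 times as fast. Without racemisation, a budget gives left-handed product of one minus exp(−budget), halved, as a share of both substrates. If racemisation keeps the two substrates equal (dynamic kinetic resolution), left-handed substrate is half of the pool, and the share is one minus exp(−budget/2). In Wednesday's flask these limits are 29.6 % and 36.2 %. Equalising runs at 3.88 h⁻¹ and death at about 1.05 h⁻¹, slower, so I commit to just under the upper limit. For Friday's I get no number, but I choose it as the best flask: its cold days spend catalyst at the larger budget, and with reagent held at its charge 31.6 % of the free catalyst charged reaches the change of temperature.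

The forecast gives 52.4 % for Friday's, 48.4 % for Saturday's, 47.7 % for Monday's and 34.7 % for Wednesday's, and names Friday's. Its ground for Friday's is “Heating equalizes the substrates quickly”. Its Wednesday's figure stands 1.5 percentage points below my upper limit.

The simulation gives 52.5 %, 48.3 %, 48.2 % and 34.8 % in that order, with Friday's highest, as forecast. Friday's figure moves by 5 points at 75.6 µM or 112 µM of free catalyst, or with the run cut to 3.03 d. Friday's has come to rest: free catalyst is 0 % at 4.00 d, and left-handed product is 52.5 % at 40.0 d. The 40.0 % of free catalyst left at Friday's change of temperature, spent at 70 °C, carried a budget of 0.359, which on a pool of 55.1 % reckons, with the two substrates held equal, to 9.1 points on top of 44.1 %. Saturday's has not come to rest: its 30.8 % of free catalyst is a budget of 0.810, a reckoned ceiling of 65.2 %, and left-handed product goes from 48.3 % at 4.00 d to 62.4 % at 40.0 d.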